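## Retrosynthetic overview

1. Andavadoic acid ⇐ saponification and diimide reduction ⇐ Wittig union of a 1,2-dioxolane aldehyde with the ylide of (8-phenyloctyl)triphenylphosphonium bromide (from PhMgBr and 1,8-dibromooctane).
2. The 1,2-dioxolane, the only ring of the target, ⇐ 5-exo intramolecular peroxy-Michael addition of a tertiary hydroperoxide to a β-methyl enoate; this sets C3.
3. The tertiary hydroperoxide (C5) ⇐ invertive perhydrolysis (H2O2/TMSOTf) of an enantiopure 2,2-disubstituted oxetane; the freed CH2CH2OH is the handle for the chain.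
4. Oxetane enoate ⇐ HWE / ozonolysis ⇐ sulfoxonium-ylide ring expansion of an epoxide ⇐ Cu-catalysed isopropenyl-Grignard opening of (S)-2-methylglycidyl tosylate ⇐ Sharpless epoxidation of methallyl alcohol.
5. Ring order: epoxide, then oxetane (auxiliary rings, steps 1–3), then the dioxolane (step 7).

Assumption: the target SMILES corresponds to (3R,5S) (C3-methyl and C5-chain cis); anhydrous ethereal H2O2 and potassium azodicarboxylate are made fresh by standard procedures and treated as reagents, not counted as steps.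

## Route

Step 1
Reactants: 1 2-methylprop-2-en-1-ol
Product: 3 (2S)-(2-methyloxiran-2-yl)methyl 4-methylbenzenesulfonate, via (2R)-2-methylglycidol 2 (not isolated)
Conditions: Ti(OiPr)4 (5 mol%), D-(−)-DIPT (6 mol%), cumene hydroperoxide, 4 Å MS, CH2Cl2, −20 °C; P(OMe)3; then TsCl, Et3N, DMAP (cat.), −10 °C; recrystallise
Reagents that add atoms: cumene hydroperoxide CC(C)(OO)c1ccccc1; 4-methylbenzenesulfonyl chloride Cc1ccc(cc1)S(Cl)(=O)=O
Why: Sharpless asymmetric epoxidation with the D-tartrate gives (R)-2-methylglycidol, trapped in situ as the tosylate (same spatial arrangement, descriptor S by CIP), which sets the quaternary centre that becomes C5 and can be enriched by recrystallisation.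

Step 2
Reactants: 3 (2S)-(2-methyloxiran-2-yl)methyl 4-methylbenzenesulfonate
Product: 4 (2S)-2-hydroxy-2,4-dimethylpent-4-en-1-yl 4-methylbenzenesulfonate
Conditions: isopropenylmagnesium bromide (1.3 equiv), CuI (10 mol%), THF, −40 → −20 °C; aq NH4Cl
Reagents that add atoms: isopropenylmagnesium bromide CC(=C)[Mg]Br
Why: Cu-catalysed Grignard opening of the epoxide at its free CH2 terminus (the neopentyl CH2OTs is not displaced) leaves the stereocentre untouched.

Step 3
Reactants: 4 (2S)-2-hydroxy-2,4-dimethylpent-4-en-1-yl 4-methylbenzenesulfonate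
Product: 6 (2S)-2-methyl-2-(2-methylprop-2-en-1-yl)oxetane, via (2S)-2-methyl-2-(2-methylprop-2-enyl)oxirane 5 (not isolated)
Conditions: Me3S(O)I (2.2 equiv), KOtBu (3.3 equiv), t-BuOH, 50 °C, 48 h
Reagents that add atoms: trimethylsulfoxonium iodide C[S+](C)(C)=O.[I-]
Why: Williamson closure gives the epoxide, which dimethylsulfoxonium methylide opens at CH2 and re-closes 4-exo-tet with loss of DMSO (Corey–Chaykovsky-type ring expansion), the C–O bond of the stereocentre being retained throughout.

Step 4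
Reactants: 6 (2S)-2-methyl-2-(2-methylprop-2-en-1-yl)oxetane
Product: 7 1-[(2R)-2-methyloxetan-2-yl]propan-2-one
Conditions: O3, CH2Cl2, −78 °C; then Me2S, −78 °C → rt
Reagents that add atoms: ozone [O-][O+]=O
Why: Ozonolysis of the 1,1-disubstituted alkene gives the methyl ketone while the oxetane is inert (descriptor changes to R only through CIP priorities).

Step 5
Reactants: 7 1-[(2R)-2-methyloxetan-2-yl]propan-2-one
Product: 8 ethyl (2E)-3-methyl-4-[(2S)-2-methyloxetan-2-yl]but-2-enoate
Conditions: (EtO)2P(O)CH2CO2Et, NaH, THF, 0 °C → rt; chromatography (minor Z isomer removed)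
Reagents that add atoms: triethyl phosphonoacetate CCOC(=O)CP(=O)(OCC)OCC
Why: Horner–Wadsworth–Emmons olefination of the methyl ketone gives the β-methyl enoate, E major, under conditions too weakly basic to open the oxetane.

Step 6
Reactants: 8 ethyl (2E)-3-methyl-4-[(2S)-2-methyloxetan-2-yl]but-2-enoate
Product: 9 ethyl (2E,5R)-5-hydroperoxy-7-hydroxy-3,5-dimethylhept-2-enoate
Conditions: H2O2 (ca. 2 M in Et2O, 10 equiv), TMSOTf (20 mol%), Et2O, −78 → −20 °C
Reagents that add atoms: hydrogen peroxide OO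
Why: Lewis-acid-promoted SN2-like perhydrolysis of the oxetane at its tertiary carbon proceeds with inversion, giving the (R)-tertiary hydroperoxide and freeing the 2-hydroxyethyl arm.

Step 7
Reactants: 9 ethyl (2E,5R)-5-hydroperoxy-7-hydroxy-3,5-dimethylhept-2-enoate
Product: 10 ethyl 2-[(3R,5S)-5-(2-hydroxyethyl)-3,5-dimethyl-1,2-dioxolan-3-yl]acetate
Conditions: Et2NH (0.5 equiv), CF3CH2OH, rt; chromatography (C3 epimer removed)
Reagents that add atoms: none
Why: The 5-exo-trig intramolecular peroxy-Michael addition closes the 1,2-dioxolane through the far more acidic and nucleophilic OOH (not the OH) and creates C3 under weak substrate control (roughly 1:1 to 2:1 expected), the (3R,5S) isomer being separated from its C3 epimer.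

Step 8
Reactants: 10 ethyl 2-[(3R,5S)-5-(2-hydroxyethyl)-3,5-dimethyl-1,2-dioxolan-3-yl]acetate
Product: 11 ethyl 2-[(3R,5R)-3,5-dimethyl-5-(2-oxoethyl)-1,2-dioxolan-3-yl]acetate
Conditions: Dess–Martin periodinane, CH2Cl2, 0 °C → rt; used crude
Reagents that add atoms: none
Why: Dess–Martin oxidation gives the aldehyde under near-neutral conditions that leave the O–O bond and ester intact (C5 descriptor becomes R by CIP only).

Step 9
Reactants: 12 phenylmagnesium bromide; 13 1,8-dibromooctane
Product: 14 (8-bromooctyl)benzene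
Conditions: Li2CuCl4 (3 mol%), THF/NMP, 0 °C → rt; 13 in 3-fold excess, recovered by distillation
Reagents that add atoms: none
Why: Kochi-type Cu-catalysed Grignard–alkyl bromide cross-coupling, kept at the mono-arylation stage by the excess dibromide.

Step 10
Reactants: 14 (8-bromooctyl)benzene
Product: 15 (8-phenyloctyl)triphenylphosphonium bromide
Conditions: PPh3, MeCN, reflux
Reagents that add atoms: triphenylphosphine c1ccc(cc1)P(c1ccccc1)c1ccccc1
Why: SN2 quaternisation of the primary bromide.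

Step 11
Reactants: 11 ethyl 2-[(3R,5R)-3,5-dimethyl-5-(2-oxoethyl)-1,2-dioxolan-3-yl]acetate; 15 (8-phenyloctyl)triphenylphosphonium bromide
Product: 17 ethyl 2-[(3R,5S)-3,5-dimethyl-5-[(2Z)-10-phenyldec-2-en-1-yl]-1,2-dioxolan-3-yl]acetate, via (8-phenyloctylidene)triphenylphosphorane 16 (not isolated)
Conditions: 15, NaHMDS, THF, −78 °C; ylide added to 11 at −78 °C, then → 0 °C
Reagents that add atoms: none
Why: Wittig olefination with the non-stabilised ylide at −78 °C is faster than enolisation of the β-peroxy aldehyde and gives mainly the Z alkene, whose geometry is irrelevant.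

Step 12
Reactants: 17 ethyl 2-[(3R,5S)-3,5-dimethyl-5-[(2Z)-10-phenyldec-2-en-1-yl]-1,2-dioxolan-3-yl]acetate
Product: 18 ethyl 2-[(3R,5S)-3,5-dimethyl-5-(10-phenyldecyl)-1,2-dioxolan-3-yl]acetate
Conditions: KO2C–N=N–CO2K (excess, portionwise), AcOH, MeOH, 0 °C → rt
Reagents that add atoms: none
Why: Diimide reduction transfers H2 to the C=C bond in a concerted way and does not cleave the O–O bond, unlike catalytic hydrogenation.

Step 13
Reactants: 18 ethyl 2-[(3R,5S)-3,5-dimethyl-5-(10-phenyldecyl)-1,2-dioxolan-3-yl]acetate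
Product: 19 andavadoic acid, 2-[(3R,5S)-3,5-dimethyl-5-(10-phenyldecyl)-1,2-dioxolan-3-yl]acetic acid
Conditions: LiOH·H2O, THF/H2O, 0 °C → rt; then 1 M HCl to pH 3
Reagents that add atoms: lithium hydroxide [Li+].[OH-]
Why: Saponification of the ethyl ester is safe because both peroxide carbons are fully substituted (no Kornblum–DeLaMare pathway), and it gives the target.

## Compound list

1 | 2-methylprop-2-en-1-ol | C=C(C)CO | starting material
2 | (2R)-2-methylglycidol | C[C@@]1(CO)CO1 | intermediate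
3 | (2S)-(2-methyloxiran-2-yl)methyl 4-methylbenzenesulfonate | C[C@@]1(COS(=O)(=O)c2ccc(C)cc2)CO1 | intermediate
4 | (2S)-2-hydroxy-2,4-dimethylpent-4-en-1-yl 4-methylbenzenesulfonate | C[C@@](O)(COS(=O)(=O)c1ccc(C)cc1)CC(C)=C | intermediate
5 | (2S)-2-methyl-2-(2-methylprop-2-en-1-yl)oxirane | C[C@]1(CC(C)=C)CO1 | intermediate
6 | (2S)-2-methyl-2-(2-methylprop-2-en-1-yl)oxetane | C[C@]1(CC(C)=C)CCO1 | intermediate
7 | 1-[(2R)-2-methyloxetan-2-yl]propan-2-one | C[C@]1(CC(C)=O)CCO1 | intermediate
8 | ethyl (2E)-3-methyl-4-[(2S)-2-methyloxetan-2-yl]but-2-enoate | C[C@]1(C/C(C)=C/C(=O)OCC)CCO1 | intermediate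
9 | ethyl (2E,5R)-5-hydroperoxy-7-hydroxy-3,5-dimethylhept-2-enoate | C[C@@](OO)(C/C(C)=C/C(=O)OCC)CCO | intermediate
10 | ethyl 2-[(3R,5S)-5-(2-hydroxyethyl)-3,5-dimethyl-1,2-dioxolan-3-yl]acetate | C[C@]1(CCO)C[C@](C)(CC(=O)OCC)OO1 | intermediate
11 | ethyl 2-[(3R,5R)-3,5-dimethyl-5-(2-oxoethyl)-1,2-dioxolan-3-yl]acetate | C[C@]1(CC=O)C[C@](C)(CC(=O)OCC)OO1 | intermediate
12 | phenylmagnesium bromide | Br[Mg]c1ccccc1 | starting material
13 | 1,8-dibromooctane | BrCCCCCCCCBr | starting material
14 | (8-bromooctyl)benzene | BrCCCCCCCCc1ccccc1 | intermediate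
15 | (8-phenyloctyl)triphenylphosphonium bromide | [Br-].c1ccc(CCCCCCCC[P+](c2ccccc2)(c2ccccc2)c2ccccc2)cc1 | intermediate
16 | (8-phenyloctylidene)triphenylphosphorane | c1ccc(CCCCCCCC=P(c2ccccc2)(c2ccccc2)c2ccccc2)cc1 | intermediate
17 | ethyl 2-[(3R,5S)-3,5-dimethyl-5-[(2Z)-10-phenyldec-2-en-1-yl]-1,2-dioxolan-3-yl]acetate | C[C@]1(C/C=C\CCCCCCCc2ccccc2)C[C@](C)(CC(=O)OCC)OO1 | intermediate
18 | ethyl 2-[(3R,5S)-3,5-dimethyl-5-(10-phenyldecyl)-1,2-dioxolan-3-yl]acetate | C[C@]1(CCCCCCCCCCc2ccccc2)C[C@](C)(CC(=O)OCC)OO1 | intermediate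
19 | andavadoic acid, 2-[(3R,5S)-3,5-dimethyl-5-(10-phenyldecyl)-1,2-dioxolan-3-yl]acetic acid | C[C@]1(CCCCCCCCCCc2ccccc2)C[C@](C)(CC(=O)O)OO1 | target

## Step count and risks

Total step count: 13. Longest linear sequence: 11 (steps 1–8 and 11–13). The chain fragment (steps 9–10) is made separately and joined at step 11.

Steps most likely to fail:

Step 6 (perhydrolysis of 8). The tertiary centre may ionise, giving elimination or partial loss of ee, and the yield may be low with the enoate present. The fallback sets out from oxetane 6 and opens the plain alkene substrate first (H2O2/Et2O, TMSOTf), giving (3R)-3-hydroperoxy-3,5-dimethylhex-5-en-1-ol F1. Both OOH and OH are then silylated (TESOTf, 2,6-lutidine, CH2Cl2, −78 °C) to give triethyl({(3R)-3,5-dimethyl-1-[(triethylsilyl)oxy]hex-5-en-3-yl}peroxy)silane F2. Cross-metathesis with ethyl acrylate (Hoveyda–Grubbs II, CH2Cl2, 40 °C) installs the acceptor, giving ethyl (2E,5R)-3,5-dimethyl-5-[(triethylsilyl)peroxy]-7-[(triethylsilyl)oxy]hept-2-enoate F3. TBAF/AcOH in THF removes both silyl groups and the freed hydroperoxide closes in the same pot, coming back to the route at 10.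

Step 7 (peroxy-Michael ring closure). The C3 selectivity may be poor, the epimers hard to separate, or the free hydroxyl may interfere. The fallback sets out from 9 and caps the primary hydroxyl with a large silyl group (TBDPSCl, imidazole, CH2Cl2, 0 °C), giving ethyl (2E,5R)-7-[(tert-butyldiphenylsilyl)oxy]-5-hydroperoxy-3,5-dimethylhept-2-enoate F4. Cyclisation with Cs2CO3 (cat.) in CF3CH2OH now differentiates a bulky arm from methyl at C5 and gives a lipophilic, UV-active product that is easier to separate, ethyl 2-[(3R,5S)-5-{2-[(tert-butyldiphenylsilyl)oxy]ethyl}-3,5-dimethyl-1,2-dioxolan-3-yl]acetate F5. HF·pyridine in THF returns to the route at 10.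

Step 11 (Wittig on the β-peroxy aldehyde). The basic ylide may trigger β-elimination (retro-Michael opening of the dioxolane). The fallback sets out from alcohol 10 and avoids the aldehyde altogether. Tosylation (TsCl, pyridine, 0 °C) gives ethyl 2-[(3R,5S)-3,5-dimethyl-5-{2-[(4-methylbenzenesulfonyl)oxy]ethyl}-1,2-dioxolan-3-yl]acetate F6. Bromide 14 is converted with Mg in THF into (8-phenyloctyl)magnesium bromide F7. Cu-catalysed sp3–sp3 coupling of the two (Li2CuCl4 cat., THF, −78 → −30 °C, slow addition) gives the saturated ester directly, coming back to the route at 18.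

## Further compounds

F1 | step 6 | (3R)-3-hydroperoxy-3,5-dimethylhex-5-en-1-ol | C[C@@](OO)(CC(C)=C)CCO
F2 | step 6 | triethyl({(3R)-3,5-dimethyl-1-[(triethylsilyl)oxy]hex-5-en-3-yl}peroxy)silane | C[C@@](OO[Si](CC)(CC)CC)(CC(C)=C)CCO[Si](CC)(CC)CC
F3 | step 6 | ethyl (2E,5R)-3,5-dimethyl-5-[(triethylsilyl)peroxy]-7-[(triethylsilyl)oxy]hept-2-enoate | C[C@@](OO[Si](CC)(CC)CC)(C/C(C)=C/C(=O)OCC)CCO[Si](CC)(CC)CC
F4 | step 7 | ethyl (2E,5R)-7-[(tert-butyldiphenylsilyl)oxy]-5-hydroperoxy-3,5-dimethylhept-2-enoate | C[C@@](OO)(C/C(C)=C/C(=O)OCC)CCO[Si](c1ccccc1)(c1ccccc1)C(C)(C)C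
F5 | step 7 | ethyl 2-[(3R,5S)-5-{2-[(tert-butyldiphenylsilyl)oxy]ethyl}-3,5-dimethyl-1,2-dioxolan-3-yl]acetate | C[C@]1(CCO[Si](c2ccccc2)(c2ccccc2)C(C)(C)C)C[C@](C)(CC(=O)OCC)OO1
F6 | step 11 | ethyl 2-[(3R,5S)-3,5-dimethyl-5-{2-[(4-methylbenzenesulfonyl)oxy]ethyl}-1,2-dioxolan-3-yl]acetate | C[C@]1(CCOS(=O)(=O)c2ccc(C)cc2)C[C@](C)(CC(=O)OCC)OO1
F7 | step 11 | (8-phenyloctyl)magnesium bromide | Br[Mg]CCCCCCCCc1ccccc1
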